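The enal is the self-aldol dimer of one piperidinyl-dodecanal, so ring A (on the β-carbon chain) and ring B (on the α-carbon chain) come from one monomer, and the last C–C bond is made by aldol condensation. In each ring (N1, C2 methyl, C3 hydroxyl, C6 chain) the array O–C3–C2(CH3)–N1–C6 is an N-acylalanine in disguise: alanine ethyl ester, acylated by the C13 chain acid, closes to a 5-ethoxyoxazole, a 2-azadiene with termini C3 and C6. Its decarboxylative Kondrat'eva Diels–Alder reaction with acrylic acid, a traceless ethylene equivalent, forms C3–C4 and C5–C6 in one operation and gives the pyridin-3-ol; all-cis hydrogenation and a lipase resolution then set the stereocenters.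

Key step: step 3

Remarks: the stereocenter of 2 is erased in step 2, so its configuration is immaterial (the L-ester is written). The racemates 9 and 10 are written with the SMILES of the enantiomer that is carried on. Compound 1 is taken as commercially available.

Step 1
Reactants: 1 13-methoxy-13-oxotridecanoic acid (monomethyl tridecanedioate); 2 ethyl L-alaninate hydrochloride
Product: 3 methyl 13-{[(2S)-1-ethoxy-1-oxopropan-2-yl]amino}-13-oxotridecanoate
Conditions: EDC·HCl, HOBt, iPr2NEt, CH2Cl2, 0 °C to rt
Reagents that add atoms: none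
Why: Carbodiimide amide coupling of a primary amine with a carboxylic acid is routine, and the configuration of the alanine carbon does not matter because step 2 flattens it.

Step 2
Reactants: 3 methyl 13-{[(2S)-1-ethoxy-1-oxopropan-2-yl]amino}-13-oxotridecanoate
Product: 4 methyl 12-(5-ethoxy-4-methyl-1,3-oxazol-2-yl)dodecanoate
Conditions: Ph3P, I2, Et3N, CH2Cl2, 0 °C to rt
Reagents that add atoms: none
Why: Cyclodehydration of an N-acyl α-amino ester (Robinson–Gabriel-type closure): the amide oxygen is activated on phosphorus and leaves as Ph3PO, the ester carbonyl oxygen closes the ring, and loss of the α-proton aromatises to the 5-ethoxyoxazole, while the remote methyl ester is untouched.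

Step 3
Reactants: 4 methyl 12-(5-ethoxy-4-methyl-1,3-oxazol-2-yl)dodecanoate; 5 acrylic acid
Product: 8 methyl 12-(5-hydroxy-6-methylpyridin-2-yl)dodecanoate, via oxa-bridged cycloadduct acid 6 (not isolated), via 3-oxo-3,4-dihydropyridine-4-carboxylic acid 7 (not isolated)
Conditions: acrylic acid (3 equiv), hydroquinone (cat.), toluene, 110 °C
Reagents that add atoms: none
Why: The 5-ethoxyoxazole 4 is an electron-rich 2-azadiene (C2=N3–C4=C5) that undergoes a concerted, normal-electron-demand [4+2] cycloaddition with acrylic acid across C2 and C5, the Kondrat'eva pyridine synthesis in its decarboxylative form, so that the bond from the chain-bearing carbon to the β-carbon of the acid and the bond from the ethoxy-bearing carbon to its α-carbon (C6–C5 and C3–C4 of the later piperidine) form together. The six-membered ring is closed by this intermolecular cycloaddition, which gives the oxygen-bridged adduct 6; the acid medium then opens the bridge, ethanol is lost, and the β-keto acid 7 loses CO2 as it aromatises, which leaves the two alkene carbons as the unsubstituted C4 and C5 of pyridinol 8. No stereocenter of the product arises, because every ring carbon ends sp2 and the transient centers of 6 are destroyed; the three stereocenters are set on the flat ring in steps 4 and 6. The step needs regioselectivity, with the carboxyl-bearing carbon bonded to the ethoxy-bearing terminus, and the donor ethoxy group at that terminus secures it (ortho orientation of a 1-alkoxydiene), which matters because only this adduct leads to a β-keto acid able to decarboxylate. Chemoselectivity is no issue, since the remote methyl ester and the saturated chain are inert to the dienophile and to the heating.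

Step 4
Reactants: 8 methyl 12-(5-hydroxy-6-methylpyridin-2-yl)dodecanoate
Product: 9 methyl 12-[(2R*,5S*,6S*)-5-hydroxy-6-methylpiperidin-2-yl]dodecanoate (racemic, all-cis)
Conditions: H2 (50 bar), Rh/Al2O3 (5 wt % Rh), MeOH–AcOH, 50 °C; then aq. K2CO3
Reagents that add atoms: none
Why: Heterogeneous hydrogenation of a 2,6-dialkylpyridin-3-ol delivers all six hydrogens from the face adsorbed on the metal, so the methyl, hydroxyl and chain groups should end up all-cis (as a racemate), and rhodium is chosen to limit C–O hydrogenolysis.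

Step 5
Reactants: 9 methyl 12-[(2R*,5S*,6S*)-5-hydroxy-6-methylpiperidin-2-yl]dodecanoate (racemic)
Product: 10 tert-butyl (2S*,3S*,6R*)-3-hydroxy-6-(12-methoxy-12-oxododecyl)-2-methylpiperidine-1-carboxylate (racemic)
Conditions: Boc2O, Et3N, MeOH, 50 °C
Reagents that add atoms: di-tert-butyl dicarbonate, CC(C)(C)OC(=O)OC(=O)OC(C)(C)C
Why: Carbamate formation on the secondary amine, which is more nucleophilic than the secondary alcohol in the absence of an acyl-transfer catalyst; no stereocenter is touched.

Step 6
Reactants: 10 tert-butyl (2S*,3S*,6R*)-3-hydroxy-6-(12-methoxy-12-oxododecyl)-2-methylpiperidine-1-carboxylate (racemic)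
Product: 11 tert-butyl (2S,3S,6R)-3-hydroxy-6-(12-methoxy-12-oxododecyl)-2-methylpiperidine-1-carboxylate
Conditions: immobilised Candida antarctica lipase B, vinyl acetate, tert-butyl methyl ether, 40 °C, stopped just past half conversion; chromatography
Reagents that add atoms: none
Why: Lipase-catalysed kinetic resolution by enantioselective transesterification: by the empirical size rule for lipase acylation of secondary alcohols (large group C2 with nitrogen and methyl, medium group C4) the (3R)-carbinol should be acetylated, so the (2S,3S,6R) alcohol should remain and is separated from the (2R,3R,6S) acetate, which fixes the absolute configuration of all three centers because their relative configuration is already locked.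

Step 7
Reactants: 11 tert-butyl (2S,3S,6R)-3-hydroxy-6-(12-methoxy-12-oxododecyl)-2-methylpiperidine-1-carboxylate
Product: 12 tert-butyl (2S,3S,6R)-3-hydroxy-2-methyl-6-(12-oxododecyl)piperidine-1-carboxylate
Conditions: iBu2AlH (2.4 equiv), CH2Cl2, −78 °C; MeOH, then aq. potassium sodium tartrate
Reagents that add atoms: none
Why: Partial reduction of a methyl ester with iBu2AlH at −78 °C stops at the aluminium hemiacetal, which gives the aldehyde on work-up; the first equivalent is consumed by the free hydroxyl and the Boc carbamate is inert at this temperature.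

Step 8
Reactants: 12 tert-butyl (2S,3S,6R)-3-hydroxy-2-methyl-6-(12-oxododecyl)piperidine-1-carboxylate (two molecules)
Product: 14 (E)-2-{10-[(2R,5S,6S)-1-(tert-butoxycarbonyl)-5-hydroxy-6-methylpiperidin-2-yl]decyl}-14-[(2R,5S,6S)-1-(tert-butoxycarbonyl)-5-hydroxy-6-methylpiperidin-2-yl]tetradec-2-enal, via aldol adduct 13 (not isolated)
Conditions: pyrrolidine (0.2 equiv), PhCO2H (0.2 equiv), toluene, 25 °C
Reagents that add atoms: none
Why: Amine-catalysed self-aldol condensation (enamine of one aldehyde adds to a second, then water is eliminated) of an unbranched aldehyde gives the 2-alkyl-2-enal, whose (E)-isomer with the chain trans to the formyl group is the thermodynamic product, and the α-branched enal is far less prone to further enamine chemistry than 12.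

Step 9
Reactants: 14 the bis-Boc enal
Product: 15 (E)-2-{10-[(2R,5S,6S)-5-hydroxy-6-methylpiperidin-2-yl]decyl}-14-[(2R,5S,6S)-5-hydroxy-6-methylpiperidin-2-yl]tetradec-2-enal (CNP0177491.1)
Conditions: CF3CO2H, CH2Cl2, 0 °C; then cold aq. NaHCO3
Reagents that add atoms: none
Why: Acidolysis of the two tert-butyl carbamates (loss of isobutene, then decarboxylation) under conditions that should leave the enal and the secondary alcohols alone; the hindered 2,6-disubstituted amines are set free without touching any stereocenter.

Compound list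
1 | 13-methoxy-13-oxotridecanoic acid | COC(=O)CCCCCCCCCCCC(=O)O | starting material
2 | ethyl L-alaninate hydrochloride | C[C@H](N)C(=O)OCC.Cl | starting material
3 | methyl 13-{[(2S)-1-ethoxy-1-oxopropan-2-yl]amino}-13-oxotridecanoate | CCOC(=O)[C@H](C)NC(=O)CCCCCCCCCCCC(=O)OC | intermediate
4 | methyl 12-(5-ethoxy-4-methyl-1,3-oxazol-2-yl)dodecanoate | CCOc1oc(CCCCCCCCCCCC(=O)OC)nc1C | intermediate
5 | acrylic acid | C=CC(=O)O | starting material
6 | 4-ethoxy-1-(12-methoxy-12-oxododecyl)-3-methyl-7-oxa-2-azabicyclo[2.2.1]hept-2-ene-5-carboxylic acid (racemic, stereoisomer mixture, not isolated) | CCOC12C(C(=O)O)CC(CCCCCCCCCCCC(=O)OC)(O1)N=C2C | intermediate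
7 | 6-(12-methoxy-12-oxododecyl)-2-methyl-3-oxo-3,4-dihydropyridine-4-carboxylic acid (not isolated) | CC1=NC(CCCCCCCCCCCC(=O)OC)=CC(C(=O)O)C1=O | intermediate
8 | methyl 12-(5-hydroxy-6-methylpyridin-2-yl)dodecanoate | Cc1nc(CCCCCCCCCCCC(=O)OC)ccc1O | intermediate
9 | methyl 12-[(2R*,5S*,6S*)-5-hydroxy-6-methylpiperidin-2-yl]dodecanoate (racemate, all-cis) | C[C@@H]1N[C@H](CCCCCCCCCCCC(=O)OC)CC[C@@H]1O | intermediate
10 | tert-butyl (2S*,3S*,6R*)-3-hydroxy-6-(12-methoxy-12-oxododecyl)-2-methylpiperidine-1-carboxylate (racemate, all-cis) | C[C@@H]1N(C(=O)OC(C)(C)C)[C@H](CCCCCCCCCCCC(=O)OC)CC[C@@H]1O | intermediate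
11 | tert-butyl (2S,3S,6R)-3-hydroxy-6-(12-methoxy-12-oxododecyl)-2-methylpiperidine-1-carboxylate (single enantiomer) | C[C@@H]1N(C(=O)OC(C)(C)C)[C@H](CCCCCCCCCCCC(=O)OC)CC[C@@H]1O | intermediate
12 | tert-butyl (2S,3S,6R)-3-hydroxy-2-methyl-6-(12-oxododecyl)piperidine-1-carboxylate | C[C@@H]1N(C(=O)OC(C)(C)C)[C@H](CCCCCCCCCCCC=O)CC[C@@H]1O | intermediate
13 | 2-{10-[(2R,5S,6S)-1-(tert-butoxycarbonyl)-5-hydroxy-6-methylpiperidin-2-yl]decyl}-3-hydroxy-14-[(2R,5S,6S)-1-(tert-butoxycarbonyl)-5-hydroxy-6-methylpiperidin-2-yl]tetradecanal (aldol adduct, diastereomer mixture at C2 and C3, not isolated) | C[C@@H]1N(C(=O)OC(C)(C)C)[C@H](CCCCCCCCCCCC(O)C(C=O)CCCCCCCCCC[C@@H]2CC[C@H](O)[C@H](C)N2C(=O)OC(C)(C)C)CC[C@@H]1O | intermediate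
14 | (E)-2-{10-[(2R,5S,6S)-1-(tert-butoxycarbonyl)-5-hydroxy-6-methylpiperidin-2-yl]decyl}-14-[(2R,5S,6S)-1-(tert-butoxycarbonyl)-5-hydroxy-6-methylpiperidin-2-yl]tetradec-2-enal | C[C@@H]1N(C(=O)OC(C)(C)C)[C@H](CCCCCCCCCCC/C=C(/C=O)CCCCCCCCCC[C@@H]2CC[C@H](O)[C@H](C)N2C(=O)OC(C)(C)C)CC[C@@H]1O | intermediate
15 | (E)-2-{10-[(2R,5S,6S)-5-hydroxy-6-methylpiperidin-2-yl]decyl}-14-[(2R,5S,6S)-5-hydroxy-6-methylpiperidin-2-yl]tetradec-2-enal | C[C@@H]1N[C@H](CCCCCCCCCCC/C=C(/C=O)CCCCCCCCCC[C@@H]2CC[C@H](O)[C@H](C)N2)CC[C@@H]1O | target

Total step count: 9. Longest linear sequence: 9 steps (1 to 15).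

Steps most likely to fail

Step 3. The alkoxyoxazole may be opened hydrolytically by the acid back to the acylamino ester faster than it cycloadds, or the cycloaddition may take the reverse orientation, whose adduct cannot decarboxylate. The fallback sets out from 4 and comes back at 8. It drops the activating carboxyl group and uses ethene itself under pressure (ethene 60 bar, CF3CO2H cat., toluene, 180 °C, autoclave), a Kondrat'eva reaction with an unactivated alkene. The adduct methyl 12-(4-ethoxy-3-methyl-7-oxa-2-azabicyclo[2.2.1]hept-2-en-1-yl)dodecanoate F1 opens and loses ethanol to give 8, with no regiochemical question and no decarboxylation to rely on.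

Step 6. The enzyme may acylate slowly or discriminate poorly between the enantiomers at a carbinol flanked by the methyl-bearing carbon and the bulky carbamate. The fallback sets out from 10 and comes back at 11. It replaces the kinetic resolution by a covalent one: esterification with (S)-2-methoxy-2-phenylacetic acid (DCC, DMAP cat., CH2Cl2, 0 °C) should give tert-butyl (2S,3S,6R)-3-{[(2S)-2-methoxy-2-phenylacetyl]oxy}-6-(12-methoxy-12-oxododecyl)-2-methylpiperidine-1-carboxylate F2 and its diastereomer tert-butyl (2R,3R,6S)-3-{[(2S)-2-methoxy-2-phenylacetyl]oxy}-6-(12-methoxy-12-oxododecyl)-2-methylpiperidine-1-carboxylate F3. These are to be separated by chromatography and assigned by the NMR shielding model for such esters. Methanolysis of F2 (K2CO3, MeOH, rt) returns 11.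

Step 8. The enamine of the starting aldehyde may add to the enal product in a Michael sense and oligomerise, or dehydration may stay incomplete. The fallback sets out from 12 and comes back at 14. One half of 12 is α-methylenated (aq. CH2O, pyrrolidine and propionic acid cat., iPrOH, 45 °C) to tert-butyl (2S,3S,6R)-6-(11-formyldodec-11-en-1-yl)-3-hydroxy-2-methylpiperidine-1-carboxylate F4. The other half is converted by Wittig methylenation (Ph3PCH3Br, KN(SiMe3)2 in excess, THF, 0 °C) to tert-butyl (2S,3S,6R)-3-hydroxy-2-methyl-6-(tridec-12-en-1-yl)piperidine-1-carboxylate F5. Cross metathesis of F4 with F5 (second-generation Hoveyda–Grubbs catalyst RuCl2(H2IMes)(=CH-C6H4-2-OiPr), CH2Cl2, 40 °C) should give the (E)-trisubstituted enal 14 with loss of ethene.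

Further compounds
F1 | step 3 | methyl 12-(4-ethoxy-3-methyl-7-oxa-2-azabicyclo[2.2.1]hept-2-en-1-yl)dodecanoate (racemic) | CCOC12CCC(CCCCCCCCCCCC(=O)OC)(O1)N=C2C
F2 | step 6 | tert-butyl (2S,3S,6R)-3-{[(2S)-2-methoxy-2-phenylacetyl]oxy}-6-(12-methoxy-12-oxododecyl)-2-methylpiperidine-1-carboxylate | C[C@@H]1N(C(=O)OC(C)(C)C)[C@H](CCCCCCCCCCCC(=O)OC)CC[C@@H]1OC(=O)[C@@H](OC)c2ccccc2
F3 | step 6 | tert-butyl (2R,3R,6S)-3-{[(2S)-2-methoxy-2-phenylacetyl]oxy}-6-(12-methoxy-12-oxododecyl)-2-methylpiperidine-1-carboxylate | C[C@H]1N(C(=O)OC(C)(C)C)[C@@H](CCCCCCCCCCCC(=O)OC)CC[C@H]1OC(=O)[C@@H](OC)c2ccccc2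
F4 | step 8 | tert-butyl (2S,3S,6R)-6-(11-formyldodec-11-en-1-yl)-3-hydroxy-2-methylpiperidine-1-carboxylate | C[C@@H]1N(C(=O)OC(C)(C)C)[C@H](CCCCCCCCCCC(=C)C=O)CC[C@@H]1O
F5 | step 8 | tert-butyl (2S,3S,6R)-3-hydroxy-2-methyl-6-(tridec-12-en-1-yl)piperidine-1-carboxylate | C[C@@H]1N(C(=O)OC(C)(C)C)[C@H](CCCCCCCCCCCC=C)CC[C@@H]1O
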